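**Plan**
1. Retrosynthetic cuts: first the bond between oxolane C2 and the ipso carbon of the 3,4,5-trimethoxyphenyl ring; then the O1–C2 acetal bond, which unrolls the ring to a 2-(dimethoxymethyl)butane-1,4-diol, the reduced form of a trans-α,β-disubstituted γ-lactone; then the lactone Cα–CH(OMe)2 bond and the Cβ–CH2CO bond.
2. Forward order: acyl oxazolidinone, alkylation, (S)-β-veratryl-γ-butyrolactone, trans α-dimethoxymethylation, LiAlH4/acid ring switch (lactone ring opened, oxolane closed through the acetal carbon), pivalate, aryl joined at C2, ester removed.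
3. Enabling feature: C2 is the only acetal-level carbon of the target and sits next to ring O1, so O1–C2 can be ionised to a five-membered oxocarbenium ion. The C3 CH2O arm and the C4 benzyl arm are cis on the oxolane and screen one face, and the C3 arm carries a pivalate that can bridge to C2.
4. Stereochemistry: C4 from alkylation on the (R)-4-benzyloxazolidinone; C3 from alkylation of the lactone enolate anti to C4 (trans on the lactone becomes cis on the oxolane after the ring switch); C2 from aryl delivery anti to both arms.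

Key step: step 7

Remark on the chemistry: (3,4,5-trimethoxyphenyl)magnesium bromide 14 is assumed to be bought as its THF solution (otherwise made from 5-bromo-1,2,3-trimethoxybenzene and magnesium). Compounds 12, 13 and 15 are carried as mixtures at C2, which step 7 erases.

Step 1
Reactants: 1 3-(3,4-dimethoxyphenyl)propanoic acid; 2 (4R)-4-benzyl-1,3-oxazolidin-2-one
Product: 4 (4R)-4-benzyl-3-[3-(3,4-dimethoxyphenyl)propanoyl]-1,3-oxazolidin-2-one, via mixed pivalic anhydride 3 (not isolated)
Conditions: PivCl, Et3N, THF, −20 °C; then LiCl, 2, −20 °C → rt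
Reagents that add atoms: none
Why: N-acylation of the oxazolidinone by the mixed anhydride (acyl transfer, auxiliary loading) is standard, tolerates the veratryl ring and forms no stereocentre.

Step 2
Reactants: 4 (4R)-4-benzyl-3-[3-(3,4-dimethoxyphenyl)propanoyl]-1,3-oxazolidin-2-one
Product: 6 tert-butyl (3S)-3-[(4R)-4-benzyl-2-oxo-1,3-oxazolidine-3-carbonyl]-4-(3,4-dimethoxyphenyl)butanoate, via sodium Z-enolate 5 (not isolated)
Conditions: NaHMDS, THF, −78 °C; then BrCH2CO2t-Bu, −78 → −40 °C
Reagents that add atoms: tert-butyl bromoacetate CC(C)(C)OC(=O)CBr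
Why: In this Evans asymmetric alkylation the chelated Z-enolate 5 should be alkylated on the face opposite the benzyl group of the (R)-auxiliary, which sets the new centre as S (the future C4 of the oxolane).

Step 3
Reactants: 6 tert-butyl (3S)-3-[(4R)-4-benzyl-2-oxo-1,3-oxazolidine-3-carbonyl]-4-(3,4-dimethoxyphenyl)butanoate
Product: 8 (4S)-4-[(3,4-dimethoxyphenyl)methyl]oxolan-2-one, via hydroxy tert-butyl ester 7 (not isolated)
Conditions: LiBH4, H2O (1 equiv), Et2O, 0 °C; then p-TsOH·H2O (cat.), toluene, 80 °C
Reagents that add atoms: none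
Why: Chemoselective borohydride reduction of the imide carbonyl (the tert-butyl ester is spared and auxiliary 2 is released for recovery) followed by acid-catalysed lactonisation of the γ-hydroxy ester leaves the stereocentre untouched.

Step 4
Reactants: 8 (4S)-4-[(3,4-dimethoxyphenyl)methyl]oxolan-2-one
Product: 10 (3R,4S)-3-(dimethoxymethyl)-4-[(3,4-dimethoxyphenyl)methyl]oxolan-2-one, via silyl ketene acetal 9 (not isolated)
Conditions: LDA, TMSCl (in situ quench), THF, −78 °C; then HC(OMe)3, TMSOTf (10 mol %), CH2Cl2, −78 °C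
Reagents that add atoms: trimethyl orthoformate COC(OC)OC
Why: In this Mukaiyama-type aldol addition to an orthoester the dimethoxycarbenium ion should attack silyl ketene acetal 9 anti to the C4 benzyl group, so the new C3 centre is R and trans to C4, which is also the thermodynamically preferred arrangement.

Step 5
Reactants: 10 (3R,4S)-3-(dimethoxymethyl)-4-[(3,4-dimethoxyphenyl)methyl]oxolan-2-one
Product: 12 [(3S,4S)-4-[(3,4-dimethoxyphenyl)methyl]-2-methoxyoxolan-3-yl]methanol, via diol acetal 11 (not isolated)
Conditions: LiAlH4, THF, 0 °C; then PPTS (10 mol %), 4 Å MS, CH2Cl2, rt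
Reagents that add atoms: none
Why: Hydride reduction of the lactone gives 1,4-diol 11, and acid-catalysed intramolecular transacetalisation (5-exo-trig closure by the only hydroxyl that can reach the acetal carbon in a five-membered ring) moves the ring onto the acetal carbon, so the trans lactone substituents become the cis C3/C4 arms of 12 without either stereocentre being touched.

Step 6
Reactants: 12 [(3S,4S)-4-[(3,4-dimethoxyphenyl)methyl]-2-methoxyoxolan-3-yl]methanol
Product: 13 [(3S,4S)-4-[(3,4-dimethoxyphenyl)methyl]-2-methoxyoxolan-3-yl]methyl 2,2-dimethylpropanoate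
Conditions: PivCl, pyridine, DMAP (cat.), CH2Cl2, 0 °C → rt
Reagents that add atoms: pivaloyl chloride CC(C)(C)C(=O)Cl
Why: DMAP-catalysed esterification of the primary alcohol installs a pivalate that resists arylzinc reagents and can act as a participating group towards C2, while the acetal is stable to the basic medium.

Step 7
Reactants: 13 [(3S,4S)-4-[(3,4-dimethoxyphenyl)methyl]-2-methoxyoxolan-3-yl]methyl 2,2-dimethylpropanoate; 14 (3,4,5-trimethoxyphenyl)magnesium bromide
Product: 17 [(2R,3S,4S)-4-[(3,4-dimethoxyphenyl)methyl]-2-(3,4,5-trimethoxyphenyl)oxolan-3-yl]methyl 2,2-dimethylpropanoate, via bromo-oxolane pivalate 15 (not isolated), via arylzinc bromide 16 (not isolated)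
Conditions: 13, TMSBr, CH2Cl2, −40 → 0 °C (gives 15); 14, ZnBr2, THF, 0 °C (gives 16); then 15 added to 16, −40 → 0 °C
Reagents that add atoms: none
Why: TMSBr converts both anomers of acetal 13 into α-bromo ether 15, whose zinc/magnesium-halide-assisted ionisation gives the five-membered oxocarbenium ion O1=C2(+) (capped reversibly on the C3 face by the pivalate carbonyl as a cis-fused 1,3-dioxan-2-ylium ion), and arylzinc 16 transfers its ipso carbon to C2. The closest known reaction types are the arylzinc C-arylation of pivaloylated glycosyl bromides and the organozinc substitution of 2-halo and 2-sulfonyl cyclic ethers. No ring is closed in this step. The new C2 stereocentre is under substrate control: the C3 CH2OPiv and C4 benzyl arms are cis and fill one face of the cation, so inside attack on the envelope that keeps the C4 benzyl pseudoequatorial, backed by the bridging pivalate, should place the aryl group anti to both arms (2R, 2,3-trans). The step needs facial selectivity (secured as above, with both anomers converging on one planar cation), ipso regioselectivity in the arene (fixed by the C–Zn bond, whereas free 1,2,3-trimethoxybenzene would be attacked at C4), and chemoselectivity (the arylzinc spares the pivalate, and fast capture at low temperature should outrun loss of H3 to the enol ether and Friedel–Crafts capture by the pendant veratryl ring).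

Step 8
Reactants: 17 [(2R,3S,4S)-4-[(3,4-dimethoxyphenyl)methyl]-2-(3,4,5-trimethoxyphenyl)oxolan-3-yl]methyl 2,2-dimethylpropanoate
Product: 18 [(2R,3S,4S)-4-[(3,4-dimethoxyphenyl)methyl]-2-(3,4,5-trimethoxyphenyl)oxolan-3-yl]methanol
Conditions: LiAlH4, THF, 0 °C
Reagents that add atoms: none
Why: Hydride reduction of the pivalate ester frees the primary alcohol, and the aryl ethers, the benzylic ether C2 and the three stereocentres (none epimerisable here) should be unaffected.

**Compound list**
1 | 3-(3,4-dimethoxyphenyl)propanoic acid | COc1ccc(CCC(=O)O)cc1OC | starting material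
2 | (4R)-4-benzyl-1,3-oxazolidin-2-one | O=C1N[C@H](Cc2ccccc2)CO1 | starting material
3 | 3-(3,4-dimethoxyphenyl)propanoic pivalic anhydride | COc1ccc(CCC(=O)OC(=O)C(C)(C)C)cc1OC | intermediate
4 | (4R)-4-benzyl-3-[3-(3,4-dimethoxyphenyl)propanoyl]-1,3-oxazolidin-2-one | COc1ccc(CCC(=O)N2[C@H](Cc3ccccc3)COC2=O)cc1OC | intermediate
5 | sodium (Z)-enolate of 4 | COc1ccc(C/C=C(\[O-])N2[C@H](Cc3ccccc3)COC2=O)cc1OC.[Na+] | intermediate
6 | tert-butyl (3S)-3-[(4R)-4-benzyl-2-oxo-1,3-oxazolidine-3-carbonyl]-4-(3,4-dimethoxyphenyl)butanoate | COc1ccc(C[C@@H](CC(=O)OC(C)(C)C)C(=O)N2[C@H](Cc3ccccc3)COC2=O)cc1OC | intermediate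
7 | tert-butyl (3S)-4-(3,4-dimethoxyphenyl)-3-(hydroxymethyl)butanoate | COc1ccc(C[C@@H](CC(=O)OC(C)(C)C)CO)cc1OC | intermediate
8 | (4S)-4-[(3,4-dimethoxyphenyl)methyl]oxolan-2-one | COc1ccc(C[C@@H]2COC(=O)C2)cc1OC | intermediate
9 | {[(4S)-4-[(3,4-dimethoxyphenyl)methyl]-4,5-dihydrofuran-2-yl]oxy}trimethylsilane | COc1ccc(C[C@@H]2COC(O[Si](C)(C)C)=C2)cc1OC | intermediate
10 | (3R,4S)-3-(dimethoxymethyl)-4-[(3,4-dimethoxyphenyl)methyl]oxolan-2-one (trans) | COc1ccc(C[C@@H]2COC(=O)[C@H]2C(OC)OC)cc1OC | intermediate
11 | (2S,3S)-2-(dimethoxymethyl)-3-[(3,4-dimethoxyphenyl)methyl]butane-1,4-diol | COc1ccc(C[C@H](CO)[C@@H](CO)C(OC)OC)cc1OC | intermediate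
12 | [(3S,4S)-4-[(3,4-dimethoxyphenyl)methyl]-2-methoxyoxolan-3-yl]methanol (3,4-cis, both C2 anomers) | COc1ccc(C[C@@H]2COC(OC)[C@@H]2CO)cc1OC | intermediate
13 | [(3S,4S)-4-[(3,4-dimethoxyphenyl)methyl]-2-methoxyoxolan-3-yl]methyl 2,2-dimethylpropanoate (both C2 anomers) | COc1ccc(C[C@@H]2COC(OC)[C@@H]2COC(=O)C(C)(C)C)cc1OC | intermediate
14 | (3,4,5-trimethoxyphenyl)magnesium bromide | COc1cc([Mg]Br)cc(OC)c1OC | starting material
15 | [(3S,4S)-2-bromo-4-[(3,4-dimethoxyphenyl)methyl]oxolan-3-yl]methyl 2,2-dimethylpropanoate | COc1ccc(C[C@@H]2COC(Br)[C@@H]2COC(=O)C(C)(C)C)cc1OC | intermediate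
16 | (3,4,5-trimethoxyphenyl)zinc bromide | COc1cc([Zn]Br)cc(OC)c1OC | intermediate
17 | [(2R,3S,4S)-4-[(3,4-dimethoxyphenyl)methyl]-2-(3,4,5-trimethoxyphenyl)oxolan-3-yl]methyl 2,2-dimethylpropanoate | COc1ccc(C[C@@H]2CO[C@@H](c3cc(OC)c(OC)c(OC)c3)[C@@H]2COC(=O)C(C)(C)C)cc1OC | intermediate
18 | [(2R,3S,4S)-4-[(3,4-dimethoxyphenyl)methyl]-2-(3,4,5-trimethoxyphenyl)oxolan-3-yl]methanol | COc1ccc(C[C@@H]2CO[C@@H](c3cc(OC)c(OC)c(OC)c3)[C@@H]2CO)cc1OC | target

Total step count: 8. Longest linear sequence: 8 steps (1 → 18).

**Steps most likely to fail**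

Step 7. The oxocarbenium ion may lose H3 to give the endocyclic enol ether (which would also scramble C3), may be captured intramolecularly by the veratryl ring, or may be arylated with incomplete facial selectivity before the arylzinc delivers cleanly. The fallback sets out from 12 and returns to the route at 18. Aqueous acid hydrolysis of the methyl acetal (AcOH, H2O, THF) should give the lactol (3S,4S)-4-[(3,4-dimethoxyphenyl)methyl]-3-(hydroxymethyl)oxolan-2-ol F1. Excess Grignard reagent 14 (THF, 0 °C → rt) should add to its open hydroxy-aldehyde form to give the triol (2S,3S)-2-[(3,4-dimethoxyphenyl)methyl]-3-[hydroxy(3,4,5-trimethoxyphenyl)methyl]butane-1,4-diol F2 as a mixture of carbinol epimers. Mild acid (CSA, CH2Cl2) should then ionise the benzylic carbinol; the only hydroxyl able to close a five-membered ring captures the cation, and this thermodynamically controlled cyclodehydration should give the 2,3-trans oxolane 18 directly. In this variant the aryl–carbon bond comes from carbonyl addition and C2 is set in the separate ring closure.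

Step 4. The silyl ketene acetal may hydrolyse back to 8, and the product acetal may lose methanol to the α-methoxymethylene lactone (erasing C3) or react with a second ketene acetal. The fallback sets out from 8 and returns at 10. Claisen formylation (NaH, ethyl formate, THF) should give (4S)-4-[(3,4-dimethoxyphenyl)methyl]-3-(hydroxymethylidene)oxolan-2-one F3. Acid-catalysed acetalisation under equilibrating conditions (HC(OMe)3, MeOH, cat. TsOH) should then give the trans acetal 10 as the more stable C3 epimer.

Step 5. During the acid-mediated ring switch the acyclic oxocarbenium ion may be diverted into intermolecular acetal exchange or into Friedel–Crafts closure onto the veratryl ring, and the anomeric mixture may be hard to purify. The fallback sets out from 11 and returns at 17. Benzenesulfinic acid with CaCl2 in CH2Cl2 should close the ring and trap the cyclic cation as the sulfone [(3S,4S)-2-(benzenesulfonyl)-4-[(3,4-dimethoxyphenyl)methyl]oxolan-3-yl]methanol F4. Pivaloylation (PivCl, pyridine) should give [(3S,4S)-2-(benzenesulfonyl)-4-[(3,4-dimethoxyphenyl)methyl]oxolan-3-yl]methyl 2,2-dimethylpropanoate F5. Treating F5 with arylzinc 16 and ZnBr2 in THF should displace the sulfinate through the same oxocarbenium ion and give 17.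

**Further compounds**
F1 | step 7 | (3S,4S)-4-[(3,4-dimethoxyphenyl)methyl]-3-(hydroxymethyl)oxolan-2-ol | COc1ccc(C[C@@H]2COC(O)[C@@H]2CO)cc1OC
F2 | step 7 | (2S,3S)-2-[(3,4-dimethoxyphenyl)methyl]-3-[hydroxy(3,4,5-trimethoxyphenyl)methyl]butane-1,4-diol | COc1ccc(C[C@H](CO)[C@@H](CO)C(O)c2cc(OC)c(OC)c(OC)c2)cc1OC
F3 | step 4 | (4S)-4-[(3,4-dimethoxyphenyl)methyl]-3-(hydroxymethylidene)oxolan-2-one | COc1ccc(C[C@@H]2COC(=O)C2=CO)cc1OC
F4 | step 5 | [(3S,4S)-2-(benzenesulfonyl)-4-[(3,4-dimethoxyphenyl)methyl]oxolan-3-yl]methanol | COc1ccc(C[C@@H]2COC(S(=O)(=O)c3ccccc3)[C@@H]2CO)cc1OC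
F5 | step 5 | [(3S,4S)-2-(benzenesulfonyl)-4-[(3,4-dimethoxyphenyl)methyl]oxolan-3-yl]methyl 2,2-dimethylpropanoate | COc1ccc(C[C@@H]2COC(S(=O)(=O)c3ccccc3)[C@@H]2COC(=O)C(C)(C)C)cc1OC
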